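At 2.5 min each earlier run has its last reading, and each new flask is read at that same time.

| flask | substrate | reagent in the second phase | remark | time | volume of the second phase over the first |
|---|---|---|---|---|---|
| green | 0.0028 M | 0.060 M | run made earlier |  |  |
| violet | 0.017 M | 0.060 M | run made earlier |  |  |
| amber | 0.051 M | 0.060 M | run made earlier |  |  |
| delta | 0.015 M | 0.0600 M |  | 2.5 min | 2.0 |
| zeta | 0.025 M | 0.0600 M |  | 2.5 min | 2.0 |
| alpha | 0.0040 M | 0.0600 M |  | 2.5 min | 2.0 |
| theta | 0.060 M | 0.0600 M |  | 2.5 min | 2.0 |

| run | time / min | target / % | substrate / % |
|---|---|---|---|
| green | 0.200 | 1.2 | 98.6 |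
| green | 0.417 | 5.8 | 93.8 |
| green | 0.667 | 12.5 | 87.2 |
| green | 1.33 | 31.5 | 64.6 |
| green | 2.50 | 48.9 | 34.1 |
| violet | 0.200 | 2.0 | 99.0 |
| violet | 0.417 | 5.8 | 94.4 |
| violet | 0.667 | 10.9 | 89.1 |
| violet | 1.33 | 25.1 | 72.7 |
| violet | 2.50 | 42.0 | 48.2 |
| amber | 0.200 | 1.2 | 98.8 |
| amber | 0.667 | 7.3 | 92.5 |
| amber | 1.33 | 16.1 | 82.9 |
| amber | 2.00 | 23.4 | 74.5 |
| amber | 2.50 | 27.8 | 69.4 |

(each reading ± 0.3 percentage points)

- in the second phase: reagent in the second phase; everything else is in the first
- charges count per volume of the first phase; a concentration in a rate is the amount of a species over the volume of its own phase; every rate counts per litre of the first phase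
- steps that have been proposed: reagent in the reaction phase <-> reagent in the second phase; substrate + reagent in the reaction phase -> target; reagent in the reaction phase + target -> over-reacted product; reagent in the reaction phase <-> dormant form
- the earlier runs hold the two phases in the same ratio of volumes as the flask asked about

- the flasks put in order of amount of target, in percent of the substrate charged, best first, at 2.5 min (delta / zeta / alpha / theta)
- the amount of target, in percent of the substrate charged of the flask you put first, at 2.5 min
- the amount of target, in percent of the substrate charged of the flask you put last, at 2.5 min

Count turnovers. A flask's turnover count is ln(1/x), where x is the fraction of substrate left. Both proposed steps use the reagent in the reaction phase, so its level cancels from the ratio of their rates, and target follows x. That ratio of constants is the selectivity factor. The last readings suit a factor of 0.5, which makes target 2(√x − x). For amber this gives 0.278 of the charge, and the reading is 27.8 %. The rule has a peak count, the turnovers at which target tops out: 1.39.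

What must you know well? Time, reagent in the second phase and volume ratio match the earlier runs, so they enter through the readings. The count remains. At green's x target moves by 0.0980 of the charge per turnover of count, but at amber's x by 0.555. So an error in the count weighs more near amber's charge than near green's.

Now the counts: 1.08 for green, 0.730 for violet, 0.365 for amber. They fall as the charge rises, and each lies below the peak count. So I put the lowest charge first. I take the reciprocal count as straight in the charge. Alpha then gets 1.03 turnovers and 0.481 of its charge as target. Theta, beyond amber, gets 0.323 and 0.254.

The forecast says alpha > delta > zeta > theta, with 48.2 % and 25 %, holding that “Only the exposure changes with charge”.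

The flask gives alpha > delta > zeta > theta, with 48.4 % for alpha and 25.3 % for theta.

    reagent in the reaction phase ⇌ reagent in the second phase, rate k1*([reagent in the reaction phase] - [reagent in the second phase]/K1) per volume of the first phase (partition coefficient = 1.60, kL = 0.0103 s⁻¹)
    substrate + reagent in the reaction phase → target (k = 1.19 M⁻¹ s⁻¹)
    reagent in the reaction phase + target → over-reacted product (k = 0.595 M⁻¹ s⁻¹)
    reagent in the reaction phase ⇌ dormant form (K = 1.49, k = 0.00588 s⁻¹)

Alpha keeps 34.8 % of its substrate at 2.5 min, which is 1.05 turnovers, short of the peak count 1.39. At that time alpha makes target 1.44 times faster than it uses it up, each step taken net. Theta's target has moved by 5 points with reagent in the second phase at 0.0460 M or 0.0757 M, or with the time at 1.89 min or 3.25 min, each moved with the rest held. Left to 25.0 min, theta keeps 26.5 % of its substrate, 1.33 turnovers against the peak count 1.39, and holds 50.0 % of its charge as target.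

Readings and results stem from a simulated flask with constants of no real substance; noise was put on by code.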